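Everything rests on opening the lactone bond O1–C2 of ring A (the α-alkylidene γ-lactone O1–C2(=O)–C3–C4H2–C5H) and reading carbinol C5 as a ketone. C5, the only stereocentre, carries O1, a 2-methylprop-1-enyl group and methylene C4, and lies γ to ester carbon C2. The precursor is therefore an achiral γ-keto α-alkylidene methyl ester that already holds the complete all-E trienyl butenolide chain (ring B). A ketoreductase reduces its enone carbonyl from the Re face; the (S)-hydroxyl then closes ring A on the ester with loss of methanol. One operation thus sets the stereocentre, forms the ring and delivers the target itself.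

Key step: step 12

Remarks on the chemistry:
- The CIP order at C5 is O > alkenyl carbon > C4 > H in both the ketone and the carbinol, so hydride delivery to the Re face gives (S), as the target requires.
- Compounds 3, 4, 5, 6 and 9 carry one stereocentre at the bromohydrin or epoxide carbon. They are used as racemates, because this carbon is excised as acetone in step 8.
- From compound 6 onward the polyenes are handled under argon with exclusion of light.

Step 1
Reactants: 1 (2E,6E)-farnesol
Product: 2 (2E,6E)-farnesyl acetate [(2E,6E)-3,7,11-trimethyldodeca-2,6,10-trien-1-yl acetate]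
Conditions: Ac2O, Et3N, DMAP (cat.), CH2Cl2, 0 °C → rt
Reagents that add atoms: acetic anhydride, CC(=O)OC(C)=O
Why: DMAP-catalysed acylation masks the allylic alcohol and inductively deactivates the neighbouring C2–C3 alkene towards the electrophilic bromine of step 2.

Step 2
Reactants: 2 (2E,6E)-farnesyl acetate
Product: 3 racemic (2E,6E)-10-bromo-11-hydroxy-3,7,11-trimethyldodeca-2,6-dien-1-yl acetate
Conditions: NBS (1.1 equiv), THF/H2O, 0 °C
Reagents that add atoms: N-bromosuccinimide, O=C1CCC(=O)N1Br; water, O
Why: Electrophilic bromohydrin formation in aqueous THF should pick the terminal trisubstituted alkene, because the chain coils in the polar medium and the C2–C3 alkene is deactivated, and water opens the bromonium ion at the tertiary carbon (Markovnikov); the new centre is racemic and is removed in step 8.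

Step 3
Reactants: 3 racemic terminal bromohydrin acetate
Product: 4 racemic (2E,6E)-9-(3,3-dimethyloxiran-2-yl)-3,7-dimethylnona-2,6-dien-1-ol (10,11-epoxyfarnesol)
Conditions: K2CO3, MeOH, rt
Reagents that add atoms: none
Why: Intramolecular Williamson displacement of the secondary bromide by the tertiary alkoxide closes the epoxide, and the same carbonate/methanol medium removes the acetate by transesterification.

Step 4
Reactants: 4 racemic 10,11-epoxyfarnesol
Product: 5 racemic (2E,6E)-9-(3,3-dimethyloxiran-2-yl)-3,7-dimethylnona-2,6-dienal
Conditions: MnO2 (activated, excess), CH2Cl2, rt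
Reagents that add atoms: none
Why: MnO2 oxidation is selective for allylic alcohols and should leave the epoxide and the E geometry of the conjugated alkene untouched.

Step 5
Reactants: 5 racemic epoxy enal
Product: 6 racemic 2-[(1E,3E,7E)-10-(3,3-dimethyloxiran-2-yl)-4,8-dimethyldeca-1,3,7-trien-1-yl]-4,4,5,5-tetramethyl-1,3,2-dioxaborolane
Conditions: CH2(Bpin)2, LiTMP (lithium 2,2,6,6-tetramethylpiperidide), THF, 0 °C; then 5, −78 °C → rt
Reagents that add atoms: bis(4,4,5,5-tetramethyl-1,3,2-dioxaborolan-2-yl)methane, CC1(C)OB(CB2OC(C)(C)C(C)(C)O2)OC1(C)C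
Why: Boron–Wittig olefination, in which the lithiated geminal bis(boronate) adds 1,2 to the aldehyde and syn B–O elimination gives the trans-alkenyl boronate, while the trisubstituted epoxide should be inert to the stabilised carbanion at low temperature.

Step 6
Reactants: 7 tetronic acid
Product: 8 4-bromofuran-2(5H)-one
Conditions: (COBr)2, DMF, CH2Cl2, 0 °C → rt
Reagents that add atoms: oxalyl bromide, O=C(Br)C(=O)Br
Why: Vilsmeier-type bromodehydroxylation, in which the bromoiminium salt activates the enol oxygen of the vinylogous acid and bromide substitutes at C4 by addition–elimination.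

Step 7
Reactants: 6 racemic epoxy dienyl boronate; 8 4-bromofuran-2(5H)-one
Product: 9 racemic 4-[(1E,3E,7E)-10-(3,3-dimethyloxiran-2-yl)-4,8-dimethyldeca-1,3,7-trien-1-yl]furan-2(5H)-one
Conditions: Pd(PPh3)4 (5 mol %), K3PO4 (1 M aq.), THF, 40 °C, degassed, dark
Reagents that add atoms: none
Why: Suzuki–Miyaura coupling of the activated β-bromo enoate (fast oxidative addition to zerovalent palladium) with the dienyl boronate proceeds with retention of both alkene geometries, and phosphate activates boron while being mild towards the butenolide and the epoxide.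

Step 8
Reactants: 9 racemic epoxy trienyl butenolide
Product: 10 (4E,8E,10E)-4,8-dimethyl-11-(5-oxo-2,5-dihydrofuran-3-yl)undeca-4,8,10-trienal
Conditions: H5IO6, THF/Et2O, 0 °C
Reagents that add atoms: none
Why: Periodic acid opens the trisubstituted epoxide to the glycol and cleaves it in the same flask (Malaprade-type glycol cleavage), releasing acetone and the aldehyde, whose oxygen is the former epoxide oxygen, without attacking the alkenes or the lactone.

Step 9
Reactants: 11 mesityl oxide
Product: 13 1-bromo-4-methylpent-3-en-2-one, via silyl dienol ether 12 (not isolated)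
Conditions: LiN(SiMe3)2, Me3SiCl, THF, −78 °C; then NBS, −78 → 0 °C
Reagents that add atoms: N-bromosuccinimide, O=C1CCC(=O)N1Br
Why: Kinetic deprotonation of the enone at the α′-methyl group and O-silylation give the 2-silyloxydiene, whose terminal enol-ether carbon is the most nucleophilic site towards NBS (electrophilic α-bromination of a silyl enol ether).

Step 10
Reactants: 13 1-bromo-4-methylpent-3-en-2-one; 14 methyl (triphenylphosphoranylidene)acetate
Product: 16 methyl 6-methyl-4-oxo-2-(triphenylphosphoranylidene)hept-5-enoate, via phosphonium bromide 15 (not isolated)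
Conditions: 14 (2 equiv), EtOAc, rt; filtration of the precipitated phosphonium bromide
Reagents that add atoms: none
Why: SN2 C-alkylation of the stabilised ylide by the reactive α-bromo ketone is followed by transylidation, the second equivalent of 14 removing the acidic P–C–H proton and precipitating as its salt, while conjugate addition is blocked by the β,β-dimethyl substitution.

Step 11
Reactants: 10 trienyl butenolide aldehyde; 16 keto ylide
Product: 17 methyl (2E,6E,10E,12E)-6,10-dimethyl-2-(4-methyl-2-oxopent-3-en-1-yl)-13-(5-oxo-2,5-dihydrofuran-3-yl)trideca-2,6,10,12-tetraenoate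
Conditions: toluene, 80 °C, argon, dark
Reagents that add atoms: none
Why: Wittig olefination with an α-substituted ester-stabilised ylide should place the aldehyde-derived chain trans to the ester (E), and the ylide is too weak a base and nucleophile to touch the butenolide or the ketone.

Step 12
Reactants: 17 achiral γ-keto α-alkylidene methyl ester
Product: 19 target CNP0187251.1 as (3E,5S)-3-[(4E,8E,10E)-4,8-dimethyl-11-(5-oxo-2,5-dihydrofuran-3-yl)undeca-4,8,10-trien-1-ylidene]-5-(2-methylprop-1-en-1-yl)oxolan-2-one, via (S)-hydroxy ester 18 (not isolated)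
Conditions: NADPH-dependent ketoreductase (the hit giving (S)-18, picked from a panel with members of both facial senses), NADP+ (cat.), i-PrOH (10 vol %), KH2PO4/K2HPO4 buffer pH 7.0, MgSO4 (2 mM), DMSO (10 vol %), 30 °C, dark; MTBE extraction; residual 18 closed on SiO2
Reagents that add atoms: none
Why: The enzyme binds the C5 ketone beside the nicotinamide ring and passes the hydride of NADPH to the Re face of the carbonyl while an active-site acid protonates the oxygen, giving (S)-alcohol 18, and isopropanol regenerates NADPH on the same enzyme. The closest known reaction type is the ketoreductase reduction of γ-keto esters to enantioenriched γ-lactones and of enones to allylic alcohols. Ring A then closes by 5-exo-trig attack of the C5 hydroxyl on ester carbon C2 with loss of methanol, helped by the sp2 carbon C3 that holds both arms close together. The C5 stereocentre is set by the enzyme alone (catalyst control on an achiral substrate): the 2-methylprop-1-enyl group and the long ester-bearing chain must sit in different pockets so that hydride arrives on the Re face. The step needs enantioface selectivity, 1,2- over 1,4-reduction and intact alkene geometries: the first rests on the size difference of the two ketone substituents, the second on the hydride-to-carbonyl mechanism of this enzyme class, which does not reduce C=C bonds, esters or lactones, and the third on neutral buffer at 30 °C in the dark, which also avoids ionising the allylic C5–O bond.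

Compound list
1 | (2E,6E)-farnesol | CC(C)=CCC/C(C)=C/CC/C(C)=C/CO | starting material
2 | (2E,6E)-farnesyl acetate | CC(C)=CCC/C(C)=C/CC/C(C)=C/COC(C)=O | intermediate
3 | racemic (2E,6E)-10-bromo-11-hydroxy-3,7,11-trimethyldodeca-2,6-dien-1-yl acetate | CC(C)(O)C(Br)CC/C(C)=C/CC/C(C)=C/COC(C)=O | intermediate
4 | racemic (2E,6E)-9-(3,3-dimethyloxiran-2-yl)-3,7-dimethylnona-2,6-dien-1-ol | CC1(C)OC1CC/C(C)=C/CC/C(C)=C/CO | intermediate
5 | racemic (2E,6E)-9-(3,3-dimethyloxiran-2-yl)-3,7-dimethylnona-2,6-dienal | CC1(C)OC1CC/C(C)=C/CC/C(C)=C/C=O | intermediate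
6 | racemic 2-[(1E,3E,7E)-10-(3,3-dimethyloxiran-2-yl)-4,8-dimethyldeca-1,3,7-trien-1-yl]-4,4,5,5-tetramethyl-1,3,2-dioxaborolane | CC1(C)OC1CC/C(C)=C/CC/C(C)=C/C=C/B1OC(C)(C)C(C)(C)O1 | intermediate
7 | tetronic acid | O=C1CC(=O)CO1 | starting material
8 | 4-bromofuran-2(5H)-one | O=C1C=C(Br)CO1 | intermediate
9 | racemic 4-[(1E,3E,7E)-10-(3,3-dimethyloxiran-2-yl)-4,8-dimethyldeca-1,3,7-trien-1-yl]furan-2(5H)-one | CC1(C)OC1CC/C(C)=C/CC/C(C)=C/C=C/C1=CC(=O)OC1 | intermediate
10 | (4E,8E,10E)-4,8-dimethyl-11-(5-oxo-2,5-dihydrofuran-3-yl)undeca-4,8,10-trienal | O=CCC/C(C)=C/CC/C(C)=C/C=C/C1=CC(=O)OC1 | intermediate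
11 | mesityl oxide | CC(C)=CC(C)=O | starting material
12 | 4-methyl-2-(trimethylsilyloxy)penta-1,3-diene | CC(C)=CC(=C)O[Si](C)(C)C | intermediate (not isolated)
13 | 1-bromo-4-methylpent-3-en-2-one | CC(C)=CC(=O)CBr | intermediate
14 | methyl (triphenylphosphoranylidene)acetate | COC(=O)C=P(c1ccccc1)(c1ccccc1)c1ccccc1 | starting material
15 | racemic (1-methoxy-6-methyl-1,4-dioxohept-5-en-2-yl)triphenylphosphonium bromide | COC(=O)C(CC(=O)C=C(C)C)[P+](c1ccccc1)(c1ccccc1)c1ccccc1.[Br-] | intermediate (not isolated)
16 | methyl 6-methyl-4-oxo-2-(triphenylphosphoranylidene)hept-5-enoate | COC(=O)C(CC(=O)C=C(C)C)=P(c1ccccc1)(c1ccccc1)c1ccccc1 | intermediate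
17 | methyl (2E,6E,10E,12E)-6,10-dimethyl-2-(4-methyl-2-oxopent-3-en-1-yl)-13-(5-oxo-2,5-dihydrofuran-3-yl)trideca-2,6,10,12-tetraenoate | CC(C)=CC(=O)C/C(=C\CC/C(C)=C/CC/C(C)=C/C=C/C1=CC(=O)OC1)C(=O)OC | intermediate
18 | methyl (2E,6E,10E,12E)-2-[(2S)-2-hydroxy-4-methylpent-3-en-1-yl]-6,10-dimethyl-13-(5-oxo-2,5-dihydrofuran-3-yl)trideca-2,6,10,12-tetraenoate | CC(C)=C[C@@H](O)C/C(=C\CC/C(C)=C/CC/C(C)=C/C=C/C1=CC(=O)OC1)C(=O)OC | intermediate (not isolated)
19 | (3E,5S)-3-[(4E,8E,10E)-4,8-dimethyl-11-(5-oxo-2,5-dihydrofuran-3-yl)undeca-4,8,10-trien-1-ylidene]-5-(2-methylprop-1-en-1-yl)oxolan-2-one (CNP0187251.1) | CC(C)=C[C@@H]1C/C(=C\CC/C(C)=C/CC/C(C)=C/C=C/C2=CC(=O)OC2)C(=O)O1 | target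

Total step count: 12.
Longest linear sequence: 9 steps (steps 1, 2, 3, 4, 5, 7, 8, 11, 12).

Steps most likely to fail

Step 12. The enzyme may fail to bind the long lipophilic polyene, or may deliver hydride with poor facial discrimination between two fairly large ketone substituents. The fallback replaces enzyme control by reagent control. It sets out from 17: Corey–Bakshi–Shibata reduction with (R)-2-methyl-CBS-oxazaborolidine and catecholborane in toluene at −78 °C, the alkenyl group acting as the large substituent, should deliver hydride to the same Re face. This gives the hydroxy ester 18, which lactonises on silica gel, and the route is rejoined at 19. This fallback makes no new compound (F0).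

Step 5. The lithiated bis(boronate) may deprotonate the enal at its γ-position, which would scramble the C2–C3 geometry, or add in a conjugate sense, or the elimination may give incomplete trans selectivity. The fallback replaces carbonyl olefination by alkyne homologation and hydrometalation. It sets out from 5: Colvin homologation (Me3SiCHN2, n-BuLi, THF, −78 °C → rt) should give 2,2-dimethyl-3-[(3E,7E)-3,7-dimethyldeca-3,7-dien-9-yn-1-yl]oxirane F1. Syn-hydroboration of the terminal alkyne with pinacolborane, Cp2Zr(H)Cl (10 mol %) and Et3N (10 mol %) then fixes the new alkene as E, and the route is rejoined at 6.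

Step 7. Aqueous base may hydrolyse the bromobutenolide by addition–elimination, or protodeboronation of the dienyl boronate may outrun transmetalation. The fallback is a base-free Stille coupling with the polarity of the partners reversed, setting out from 5 and 8. Takai iodo-olefination of 5 (CrCl2, CHI3, THF, 0 °C) should give 3-[(3E,7E,9E)-10-iodo-3,7-dimethyldeca-3,7,9-trien-1-yl]-2,2-dimethyloxirane F2. Stannylation of 8 with (Bu3Sn)2 and Pd(PPh3)4 in toluene at 90 °C should give 4-(tributylstannyl)furan-2(5H)-one F3. Their coupling (Pd2(dba)3, AsPh3, CuI, NMP, rt) rejoins the route at 9.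

Further compounds
F0 | step 12 | none | none
F1 | step 5 | racemic 2,2-dimethyl-3-[(3E,7E)-3,7-dimethyldeca-3,7-dien-9-yn-1-yl]oxirane | CC1(C)OC1CC/C(C)=C/CC/C(C)=C/C#C
F2 | step 7 | racemic 3-[(3E,7E,9E)-10-iodo-3,7-dimethyldeca-3,7,9-trien-1-yl]-2,2-dimethyloxirane | CC1(C)OC1CC/C(C)=C/CC/C(C)=C/C=C/I
F3 | step 7 | 4-(tributylstannyl)furan-2(5H)-one | CCCC[Sn](CCCC)(CCCC)C1=CC(=O)OC1
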